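**Retrosynthetic overview**

1. Target 18 is (R)-β-tocotrienol (chroman numbering O1, C2–C4, C4a, C5–C8, C8a; side chain C1′–C12′). Last disconnections: O–Si (17), then C2′–C3′ by Negishi sp3–sp2 coupling of iodide 10 with the (1E,5E)-alkenyl iodide 15, made in two steps from (E)-geranylacetone.
2. Iodide 10 comes from tricyclic lactol 7 by lactol reduction, removal of the C4 oxygen and iodination.
3. Key disconnection of 7: C4–C3 and O1–C2 in one operation, an amine-catalysed domino vinylogous aldol / oxa-Michael / lactolisation of salicylaldehyde 3 with prenal 4.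
4. Enabling feature: in the pyran ring (O1, C2, C3, C4, C4a, C8a) C4 is benzylic and ortho to O1, a salicyl unit taken at the aldehyde level. C3–C2(CH3)–C1′–C2′ is the skeleton of 3-methylbut-2-enal, whose CHO makes C3 a dienamine γ-carbon and C2 an iminium β-carbon and then stays as chain carbon C2′.
5. Ring order: arene from 2,5-dimethylhydroquinone (steps 1–2); pyran ring plus a temporary lactol ring in step 3; lactol ring opened in step 4; no further ring is formed.

Key step: step 3

Remark (assumption): the (S)-catalyst is chosen from the sense reported for diarylprolinol silyl ethers in this domino reaction; both catalyst enantiomers, 2,5-dimethylhydroquinone, prenal and (E)-geranylacetone are taken as commercial.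

**Route**

Step 1
Reactants: 1 2,5-dimethylhydroquinone
Product: 2 2,5-dimethyl-4-(triisopropylsilyloxy)phenol
Conditions: TIPSCl (0.9 equiv), imidazole, DMF, 0 °C to rt
Reagents that add atoms: triisopropylsilyl chloride, CC(C)[Si](Cl)(C(C)C)C(C)C
Why: Silyl ether formation on a phenol; the two hydroxyls of 1 are symmetry-equivalent, so sub-stoichiometric TIPSCl can give only one mono-ether, separable from recovered 1 and the bis-ether (both recyclable).

Step 2
Reactants: 2 2,5-dimethyl-4-(triisopropylsilyloxy)phenol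
Product: 3 2-hydroxy-3,6-dimethyl-5-(triisopropylsilyloxy)benzaldehyde
Conditions: (CH2O)n, MgCl2, Et3N, MeCN, reflux
Reagents that add atoms: paraformaldehyde (formaldehyde), C=O
Why: Magnesium-phenoxide-directed ortho-formylation (hydroxymethylation, then hydride transfer to a second formaldehyde) occurs only ortho to the free OH, and 2 has a single unsubstituted ortho position.

Step 3
Reactants: 3 2-hydroxy-3,6-dimethyl-5-(triisopropylsilyloxy)benzaldehyde, 4 3-methylbut-2-enal (prenal)
Product: 7 (2S,6S)-2,7,10-trimethyl-8-(triisopropylsilyloxy)-3,4-dihydro-2H,6H-2,6-methano-1,5-benzodioxocin-4-ol (tricyclic lactol; epimers at the hemiacetal carbon), via hydroxy enal 5 (not isolated), via open hydroxy aldehyde 6 (not isolated)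
Conditions: 4 (3 equiv), (S)-2-{bis[3,5-bis(trifluoromethyl)phenyl](trimethylsilyloxy)methyl}pyrrolidine (20 mol%), PhCO2H (20 mol%), toluene, rt
Reagents that add atoms: none
Why: The amine condenses with 4 to a cross-conjugated dienamine whose γ-CH2 adds to the aldehyde of 3 (vinylogous aldol, C3–C4 bond) to give the iminium ion of 5; the phenol then adds to the iminium β-carbon (oxa-Michael, O1–C2 bond), and hydrolysis releases 6, which is drained from all equilibria as lactol 7. The closest known reaction type is the diarylprolinol-silyl-ether-catalysed domino aldol / oxa-Michael / hemiacetalisation of salicylaldehydes with 3-methyl-2-enals (dienamine–iminium catalysis). The pyran ring closes 6-exo-trig (O1 onto the iminium β-carbon) and the temporary lactol ring closes 6-exo-trig (C4–OH onto the C=O), which is possible only when the CH2CHO arm and the C4 oxygen are cis. The catalyst sets the absolute configuration, in the sense known for this reaction type; C2 is set relative to C4 because the oxa-Michael step is reversible and only the cis isomer can lactolise. The step needs γ- over α-reactivity of the dienamine: the two equivalent γ-methyl groups of 4 leave no regiochemical choice in dienamine formation, the ortho-OH can reach a six-membered closure only after γ-attack, and the lactol trap keeps 6 from epimerising by retro-oxa-Michael.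

Step 4
Reactants: 7 tricyclic lactol
Product: 8 (2R,4S)-2-(2-hydroxyethyl)-2,5,8-trimethyl-6-(triisopropylsilyloxy)chroman-4-ol
Conditions: NaBH4, THF/MeOH, 0 °C
Reagents that add atoms: none
Why: Borohydride reduction of the lactol through its open hydroxy-aldehyde form; reduction is faster than enolisation, so the β-aryloxy aldehyde has no time for retro-oxa-Michael and C2 is kept.

Step 5
Reactants: 8 (2R,4S)-2-(2-hydroxyethyl)-2,5,8-trimethyl-6-(triisopropylsilyloxy)chroman-4-ol
Product: 9 2-[(2S)-2,5,8-trimethyl-6-(triisopropylsilyloxy)chroman-2-yl]ethanol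
Conditions: Et3SiH, CF3CO2H, CH2Cl2, 0 °C; then NaHCO3, MeOH/H2O
Reagents that add atoms: none
Why: Ionic hydrogenation: the C4 hydroxyl ionises to a benzylic cation stabilised by the ortho ring oxygen and is reduced by hydride transfer from Et3SiH, while the primary alcohol, the tertiary ether at C2 and the aryl silyl ether are inert (a transient trifluoroacetate or bridged benzylic ether of the primary OH is cleaved in the medium or on bicarbonate work-up).

Step 6
Reactants: 9 2-[(2S)-2,5,8-trimethyl-6-(triisopropylsilyloxy)chroman-2-yl]ethanol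
Product: 10 triisopropyl{[(2S)-2-(2-iodoethyl)-2,5,8-trimethylchroman-6-yl]oxy}silane
Conditions: I2, PPh3, imidazole, CH2Cl2, 0 °C to rt
Reagents that add atoms: iodine, II
Why: Appel-type iodination of the unhindered primary alcohol by SN2 displacement of the oxyphosphonium ion; no stereocentre is touched.

Step 7
Reactants: 11 (5E)-6,10-dimethylundeca-5,9-dien-2-one ((E)-geranylacetone)
Product: 13 (5E)-6,10-dimethylundeca-5,9-dien-1-yne, via enol phosphate 12 (not isolated)
Conditions: LiN(i-Pr)2, THF, −78 °C; ClP(O)(OEt)2; then LiN(i-Pr)2 (2.3 equiv), −78 °C to rt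
Reagents that add atoms: none
Why: Kinetic deprotonation of the methyl ketone at CH3, O-phosphorylation and base-induced elimination of the terminal enol phosphate should give the terminal alkyne (enol phosphate elimination) without touching the isolated trisubstituted alkenes or their geometry.

Step 8
Reactants: 13 (5E)-6,10-dimethylundeca-5,9-dien-1-yne
Product: 15 (1E,5E)-1-iodo-2,6,10-trimethylundeca-1,5,9-triene, via alkenylalane 14 (not isolated)
Conditions: AlMe3, Cp2ZrCl2 (25 mol%), CH2Cl2, 0 °C to rt; then I2, THF, −30 °C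
Reagents that add atoms: trimethylaluminium, C[Al](C)C; iodine, II
Why: Zirconium-catalysed syn-methylalumination of the terminal alkyne puts CH3 on the internal carbon and aluminium on the terminal carbon, and iodinolysis with retention gives the (E)-alkenyl iodide; isolated trisubstituted alkenes do not react.

Step 9
Reactants: 10 triisopropyl{[(2S)-2-(2-iodoethyl)-2,5,8-trimethylchroman-6-yl]oxy}silane, 15 (1E,5E)-1-iodo-2,6,10-trimethylundeca-1,5,9-triene
Product: 17 triisopropyl({(2R)-2,5,8-trimethyl-2-[(3E,7E)-4,8,12-trimethyltrideca-3,7,11-trien-1-yl]chroman-6-yl}oxy)silane, via alkylzinc iodide 16 (not isolated)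
Conditions: Zn dust, LiCl, THF, 40 °C; then 15, Pd(dppf)Cl2 (5 mol%), THF, 50 °C
Reagents that add atoms: none
Why: Negishi sp3–sp2 cross-coupling: zinc insertion into the primary C–I bond gives an alkylzinc iodide that tolerates the silyl ether, and coupling with the alkenyl iodide at zerovalent palladium proceeds with retention of the (E) geometry, the wide-bite-angle dppf ligand favouring reductive elimination over β-hydride elimination.

Step 10
Reactants: 17 O-triisopropylsilyl β-tocotrienol
Product: 18 (2R)-2,5,8-trimethyl-2-[(3E,7E)-4,8,12-trimethyltrideca-3,7,11-trien-1-yl]chroman-6-ol (β-tocotrienol)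
Conditions: Bu4NF, AcOH, THF, 0 °C, argon
Reagents that add atoms: none
Why: Fluoride-induced cleavage of the aryl silyl ether (desilylation) under buffered, oxygen-free conditions leaves the triene and the tertiary ether stereocentre untouched.

**Compound list**

1 | 2,5-dimethylbenzene-1,4-diol (2,5-dimethylhydroquinone) | Cc1cc(O)c(C)cc1O | starting material
2 | 2,5-dimethyl-4-(triisopropylsilyloxy)phenol | Cc1cc(O[Si](C(C)C)(C(C)C)C(C)C)c(C)cc1O | intermediate
3 | 2-hydroxy-3,6-dimethyl-5-(triisopropylsilyloxy)benzaldehyde | O=Cc1c(O)c(C)cc(O[Si](C(C)C)(C(C)C)C(C)C)c1C | intermediate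
4 | 3-methylbut-2-enal (prenal) | CC(C)=CC=O | starting material
5 | (2E,5S)-5-hydroxy-5-[2-hydroxy-3,6-dimethyl-5-(triisopropylsilyloxy)phenyl]-3-methylpent-2-enal (formed as its iminium ion with the catalyst; not isolated) | O=C/C=C(\C)C[C@H](O)c1c(O)c(C)cc(O[Si](C(C)C)(C(C)C)C(C)C)c1C | intermediate
6 | 2-[(2S,4S)-4-hydroxy-2,5,8-trimethyl-6-(triisopropylsilyloxy)chroman-2-yl]acetaldehyde (open form of 7; not isolated) | O=CC[C@]1(C)C[C@H](O)c2c(C)c(O[Si](C(C)C)(C(C)C)C(C)C)cc(C)c2O1 | intermediate
7 | (2S,6S)-2,7,10-trimethyl-8-(triisopropylsilyloxy)-3,4-dihydro-2H,6H-2,6-methano-1,5-benzodioxocin-4-ol: cyclic hemiacetal of 6 with a C4–O–CH(OH)–CH2–C2 bridge, (2S,4S) in chroman numbering, hemiacetal carbon as epimer mixture | OC3C[C@]1(C)C[C@H](O3)c2c(C)c(O[Si](C(C)C)(C(C)C)C(C)C)cc(C)c2O1 | intermediate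
8 | (2R,4S)-2-(2-hydroxyethyl)-2,5,8-trimethyl-6-(triisopropylsilyloxy)chroman-4-ol | OCC[C@]1(C)C[C@H](O)c2c(C)c(O[Si](C(C)C)(C(C)C)C(C)C)cc(C)c2O1 | intermediate
9 | 2-[(2S)-2,5,8-trimethyl-6-(triisopropylsilyloxy)chroman-2-yl]ethanol | OCC[C@]1(C)CCc2c(C)c(O[Si](C(C)C)(C(C)C)C(C)C)cc(C)c2O1 | intermediate
10 | triisopropyl{[(2S)-2-(2-iodoethyl)-2,5,8-trimethylchroman-6-yl]oxy}silane | ICC[C@]1(C)CCc2c(C)c(O[Si](C(C)C)(C(C)C)C(C)C)cc(C)c2O1 | intermediate
11 | (5E)-6,10-dimethylundeca-5,9-dien-2-one ((E)-geranylacetone) | CC(=O)CC/C=C(\C)CCC=C(C)C | starting material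
12 | diethyl (5E)-6,10-dimethylundeca-1,5,9-trien-2-yl phosphate (not isolated) | C=C(OP(=O)(OCC)OCC)CC/C=C(\C)CCC=C(C)C | intermediate
13 | (5E)-6,10-dimethylundeca-5,9-dien-1-yne | C#CCC/C=C(\C)CCC=C(C)C | intermediate
14 | dimethyl[(1E,5E)-2,6,10-trimethylundeca-1,5,9-trien-1-yl]alane (not isolated) | C[Al](C)/C=C(\C)CC/C=C(\C)CCC=C(C)C | intermediate
15 | (1E,5E)-1-iodo-2,6,10-trimethylundeca-1,5,9-triene | I/C=C(\C)CC/C=C(\C)CCC=C(C)C | intermediate
16 | iodo{2-[(2S)-2,5,8-trimethyl-6-(triisopropylsilyloxy)chroman-2-yl]ethyl}zinc (not isolated) | I[Zn]CC[C@]1(C)CCc2c(C)c(O[Si](C(C)C)(C(C)C)C(C)C)cc(C)c2O1 | intermediate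
17 | triisopropyl({(2R)-2,5,8-trimethyl-2-[(3E,7E)-4,8,12-trimethyltrideca-3,7,11-trien-1-yl]chroman-6-yl}oxy)silane | CC(C)=CCC/C(C)=C/CC/C(C)=C/CC[C@]1(C)CCc2c(C)c(O[Si](C(C)C)(C(C)C)C(C)C)cc(C)c2O1 | intermediate
18 | (2R)-2,5,8-trimethyl-2-[(3E,7E)-4,8,12-trimethyltrideca-3,7,11-trien-1-yl]chroman-6-ol (β-tocotrienol) | CC(C)=CCC/C(C)=C/CC/C(C)=C/CC[C@]1(C)CCc2c(C)c(O)cc(C)c2O1 | target

**Step count and risks**

Total step count: 10. Longest linear sequence: 8 steps (1 → 2 → 3 → 7 → 8 → 9 → 10 → 17 → 18; steps 1–6, 9, 10).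

Step 3 is the most likely to fail. What may go wrong is poor facial selectivity in the aldol addition or oxa-Michael ring closure, or diversion of the dienamine into α-attack and self-condensation of prenal. The fallback makes the two bonds in separate operations and sets the stereocentre by an enantioselective Wacker-type cyclisation. It sets out from 3. Wittig reaction with 1-(triphenylphosphoranylidene)propan-2-one (toluene, 80 °C) should give the enone (3E)-4-[2-hydroxy-3,6-dimethyl-5-(triisopropylsilyloxy)phenyl]but-3-en-2-one F1. Hydrogenation (H2, Pd/C, EtOAc) should give the saturated ketone 4-[2-hydroxy-3,6-dimethyl-5-(triisopropylsilyloxy)phenyl]butan-2-one F2. A second Wittig reaction with excess ethylidenetriphenylphosphorane (THF) should give the alkene 3,6-dimethyl-2-(3-methylpent-3-en-1-yl)-4-(triisopropylsilyloxy)phenol F3 as an E/Z mixture. Oxidative cyclisation of F3 with Pd(OCOCF3)2, the enantiomer of a BOXAX-type bis(oxazoline) ligand that delivers the (S)-chroman, and p-benzoquinone in MeOH (oxypalladation at divalent palladium, then β-hydride elimination) should give the vinylchroman triisopropyl{[(2S)-2-ethenyl-2,5,8-trimethylchroman-6-yl]oxy}silane F4. Hydroboration with 9-BBN gives the borane 9-{2-[(2R)-2,5,8-trimethyl-6-(triisopropylsilyloxy)chroman-2-yl]ethyl}-9-borabicyclo[3.3.1]nonane F5, which is coupled in the same flask with 15 (Pd(dppf)Cl2, K3PO4, THF/DMF/H2O) and comes back to the route at 17.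

Step 9 is second. What may go wrong is incomplete zinc insertion, or β-hydride elimination and homocoupling at the alkylpalladium stage. The fallback is a B-alkyl Suzuki–Miyaura coupling through a borate made by halogen–lithium exchange. It sets out from 10. Treatment with t-BuLi (2 equiv, Et2O, −78 °C) should give the alkyllithium {2-[(2R)-2,5,8-trimethyl-6-(triisopropylsilyloxy)chroman-2-yl]ethyl}lithium F6. Trapping with 9-methoxy-9-BBN gives the borate lithium 9-methoxy-9-{2-[(2R)-2,5,8-trimethyl-6-(triisopropylsilyloxy)chroman-2-yl]ethyl}-9-boratabicyclo[3.3.1]nonane F7. Addition of 15, Pd(dppf)Cl2 and aqueous K3PO4 in DMF at rt should bring it back to the route at 17.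

Step 5 is third. What may go wrong is side reaction of the benzylic cation (dimerisation by arene alkylation, stalling at the bridged benzylic ether) or loss of the silyl ether in acid. The fallback removes the C4 oxygen by hydrogenolysis at the lactone level and replaces steps 4 and 5. It sets out from 7. Oxidation (DMP, NaHCO3, CH2Cl2) should give the bridged lactone (2S,6S)-2,7,10-trimethyl-8-(triisopropylsilyloxy)-2H,6H-2,6-methano-1,5-benzodioxocin-4(3H)-one F8. Hydrogenolysis of its benzylic C–O bond (H2, Pd/C, EtOAc; no alkene is present at this stage) should give the acid 2-[(2S)-2,5,8-trimethyl-6-(triisopropylsilyloxy)chroman-2-yl]acetic acid F9. Reduction with BH3·THF comes back to the route at 9.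

**Further compounds**

F1 | step 3 | (3E)-4-[2-hydroxy-3,6-dimethyl-5-(triisopropylsilyloxy)phenyl]but-3-en-2-one | CC(=O)/C=C/c1c(O)c(C)cc(O[Si](C(C)C)(C(C)C)C(C)C)c1C
F2 | step 3 | 4-[2-hydroxy-3,6-dimethyl-5-(triisopropylsilyloxy)phenyl]butan-2-one | CC(=O)CCc1c(O)c(C)cc(O[Si](C(C)C)(C(C)C)C(C)C)c1C
F3 | step 3 | 3,6-dimethyl-2-(3-methylpent-3-en-1-yl)-4-(triisopropylsilyloxy)phenol (E/Z mixture) | CC=C(C)CCc1c(O)c(C)cc(O[Si](C(C)C)(C(C)C)C(C)C)c1C
F4 | step 3 | triisopropyl{[(2S)-2-ethenyl-2,5,8-trimethylchroman-6-yl]oxy}silane | C=C[C@]1(C)CCc2c(C)c(O[Si](C(C)C)(C(C)C)C(C)C)cc(C)c2O1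
F5 | step 3 | 9-{2-[(2R)-2,5,8-trimethyl-6-(triisopropylsilyloxy)chroman-2-yl]ethyl}-9-borabicyclo[3.3.1]nonane | B1(C2CCCC1CCC2)CC[C@]3(C)CCc4c(C)c(O[Si](C(C)C)(C(C)C)C(C)C)cc(C)c4O3
F6 | step 9 | {2-[(2R)-2,5,8-trimethyl-6-(triisopropylsilyloxy)chroman-2-yl]ethyl}lithium | [Li]CC[C@]1(C)CCc2c(C)c(O[Si](C(C)C)(C(C)C)C(C)C)cc(C)c2O1
F7 | step 9 | lithium 9-methoxy-9-{2-[(2R)-2,5,8-trimethyl-6-(triisopropylsilyloxy)chroman-2-yl]ethyl}-9-boratabicyclo[3.3.1]nonane | [Li+].CO[B-]1(CC[C@]2(C)CCc3c(C)c(O[Si](C(C)C)(C(C)C)C(C)C)cc(C)c3O2)C4CCCC1CCC4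
F8 | step 5 | (2S,6S)-2,7,10-trimethyl-8-(triisopropylsilyloxy)-2H,6H-2,6-methano-1,5-benzodioxocin-4(3H)-one | O=C3C[C@]1(C)C[C@H](O3)c2c(C)c(O[Si](C(C)C)(C(C)C)C(C)C)cc(C)c2O1
F9 | step 5 | 2-[(2S)-2,5,8-trimethyl-6-(triisopropylsilyloxy)chroman-2-yl]acetic acid | OC(=O)C[C@]1(C)CCc2c(C)c(O[Si](C(C)C)(C(C)C)C(C)C)cc(C)c2O1
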